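**Retrosynthetic overview**
1. 7 ⇒ 6: cut the two oxirane C–O bonds. One of the two interchangeable prenyl groups of diprenyl acylphloroglucinol 6 is epoxidised last, enantioselectively and under phenol direction (new step; sets the (S) oxirane centre).
2. 6 ⇒ 4 + 2 × 5: two aryl–CH2 bonds, made by double C-prenylation of the phloroglucinolate.
3. 4 ⇒ 1 + 2: aryl–C(=O) bond, made by Friedel–Crafts acylation; the (R) centre is bought with acid 2.
4. Ring order: the benzene ring comes with 1; the oxirane is the only ring made, in the final step.

Assumption 1: (R)-2-methylbutanoic acid of at least 98% ee is bought as a catalogue compound (dearer than its (S) antipode, but only one equivalent is used).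
Assumption 2: the sense of induction of the new step 3 is a prediction, not a known fact; if the first run gives the (R) oxirane, the (S,S) ligand (equally available) is used instead.

**Step 1**
Reactants: 1 phloroglucinol (benzene-1,3,5-triol); 2 (R)-2-methylbutanoic acid
Product: 4 (R)-2-methyl-1-(2,4,6-trihydroxyphenyl)butan-1-one, via (R)-2-methylbutanoyl chloride 3 (not isolated)
Conditions: 2, (COCl)2 (1.05 equiv), DMF (cat.), CH2Cl2, 0 °C to rt, volatiles stripped; then 1 (1.2 equiv), AlCl3 (4 equiv), CH2Cl2/MeNO2, 0 °C to rt; ice/1 M HCl
Reagents that add atoms: none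
Why: Friedel–Crafts acylation of the very electron-rich symmetric triphenol stops at the mono-C-acyl stage because the first acyl group (as its aluminium chelate) deactivates the ring; no stereocentre is made, and the (R) centre of 2 is carried through because the low temperature and the chelated, conjugated carbonyl disfavour enolisation.

**Step 2**
Reactants: 4 (R)-2-methyl-1-(2,4,6-trihydroxyphenyl)butan-1-one; 5 prenyl bromide (1-bromo-3-methylbut-2-ene, 2.1 equiv)
Product: 6 (R)-2-methyl-1-[2,4,6-trihydroxy-3,5-bis(3-methylbut-2-en-1-yl)phenyl]butan-1-one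
Conditions: 10% aq KOH, 0 °C, 1–2 h; 1 M HCl to pH 3; chromatography (mono-prenyl material recycled)
Reagents that add atoms: none
Why: Base-mediated C-alkylation of the ambident phloroglucinolate in water (hydrogen bonding shields the oxygens) puts one prenyl group on each free ring carbon; the known yield for this type is modest (about 35–45%), and the α-centre is safe because the ketone is held as a vinylogous carboxylate that does not enolise toward the side chain.

**Step 3**
Reactants: 6 (R)-2-methyl-1-[2,4,6-trihydroxy-3,5-bis(3-methylbut-2-en-1-yl)phenyl]butan-1-one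
Product: 7 (2R)-1-[3-{[(2S)-3,3-dimethyloxiran-2-yl]methyl}-2,4,6-trihydroxy-5-(3-methylbut-2-en-1-yl)phenyl]-2-methylbutan-1-one (CNP0286412.1)
Conditions: Hf(OtBu)4 (10 mol%), (R,R)-N,N'-dihydroxy-N,N'-bis(diphenylacetyl)cyclohexane-1,2-diamine (12 mol%), DMPU (1 equiv), 4 Å MS, PhC(CH3)2OOH (0.65 equiv, slow addition), toluene, −10 °C; stop at about 55% conversion; pH 7 phosphate/Na2S2O3 quench; pH 7-buffered silica (6 recovered)
Reagents that add atoms: cumene hydroperoxide, CC(C)(OO)c1ccccc1
Why: Proposed new method: phenol-directed enantioselective epoxidation of an ortho-prenyl phenol, in which the acidic 4-OH of 6 (flanked by both prenyl groups) exchanges onto the redox-inert tetravalent hafnium centre of the C2-symmetric bishydroxamate complex, the cumyl peroxide binds to the same metal, and its distal oxygen is delivered intramolecularly to the prenyl C=C four atoms away from the bound oxygen (a bishomoallylic arrangement held rigid by the arene), so the alkene and not the electron-rich ring is oxidised and the ligand pocket selects the alkene face that gives the (S) oxirane; the closest known reactions are the hafnium- or zirconium-bishydroxamic acid epoxidation of aliphatic homoallylic and bishomoallylic alcohols and the racemic VO(acac)2/t-BuOOH oxidation of 2-alkenylphenols; sub-stoichiometric peroxide leaves the second prenyl group intact (the two are interchangeable by rotation about the aryl–carbonyl bond, so either gives 7), while DMPU, sieves and low temperature hold back Lewis-acid opening of the oxirane by the neighbouring phenols.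

**Compound list**
1 | phloroglucinol (benzene-1,3,5-triol) | Oc1cc(O)cc(O)c1 | starting material
2 | (R)-2-methylbutanoic acid | CC[C@@H](C)C(=O)O | starting material
3 | (R)-2-methylbutanoyl chloride | CC[C@@H](C)C(=O)Cl | intermediate
4 | (R)-2-methyl-1-(2,4,6-trihydroxyphenyl)butan-1-one | CC[C@@H](C)C(=O)c1c(O)cc(O)cc1O | intermediate
5 | prenyl bromide (1-bromo-3-methylbut-2-ene) | CC(C)=CCBr | starting material
6 | (R)-2-methyl-1-[2,4,6-trihydroxy-3,5-bis(3-methylbut-2-en-1-yl)phenyl]butan-1-one | CC[C@@H](C)C(=O)c1c(O)c(CC=C(C)C)c(O)c(CC=C(C)C)c1O | intermediate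
7 | (2R)-1-[3-{[(2S)-3,3-dimethyloxiran-2-yl]methyl}-2,4,6-trihydroxy-5-(3-methylbut-2-en-1-yl)phenyl]-2-methylbutan-1-one | CC[C@@H](C)C(=O)c1c(O)c(CC=C(C)C)c(O)c(C[C@@H]2OC2(C)C)c1O | target

**Totals**
Total steps: 3. Longest linear sequence: 3 (1/2 → 4 → 6 → 7).

**Steps most likely to fail, with fallbacks**

Step 3 (proposed new method). The risks are:
- oxidation of the acylphloroglucinol ring;
- cyclisation of 7 on the Lewis acid to a dihydrobenzofuran or chromane;
- tight chelation of hafnium by the 2-acylphenol unit;
- low or opposite facial selectivity. The oxirane epimer of 7 differs only at a remote centre and will be hard to separate, so the diastereomer ratio equals the catalyst selectivity and must be checked by chiral HPLC.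

Fallback with known chemistry, setting out from 6 and coming back at 7. Ac2O, pyridine and DMAP give 2-[(2R)-2-methylbutanoyl]-4,6-bis(3-methylbut-2-en-1-yl)benzene-1,3,5-triyl triacetate F1. Shi epoxidation of F1 with the L-fructose-derived ketone (the antipode of the usual D-fructose-derived Shi ketone, 30 mol%), Oxone (2KHSO5·KHSO4·K2SO4, 0.7 equiv), K2CO3, Na2B4O7/Na2EDTA buffer, MeCN/dimethoxymethane, 0 °C, is run to about half conversion. This gives 2-{[(2S)-3,3-dimethyloxiran-2-yl]methyl}-6-[(2R)-2-methylbutanoyl]-4-(3-methylbut-2-en-1-yl)benzene-1,3,5-triyl triacetate F2. The (S) sense follows the established spiro transition-state model: the D-fructose-derived ketone gives (R) on ArCH2CH=C(CH3)2, so its antipode gives (S). Neutral deacetylation with immobilised Candida antarctica lipase B and n-butanol in MTBE at 35 °C, chosen so that no phenolate is generated that would open the oxirane, returns 7.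

Step 2. The risks are statistical under- and over-alkylation, geminal dialkylation and O-prenylation. Fallback setting out from 4 and coming back at 6. Allyl bromide (2.2 equiv), K2CO3, acetone at reflux give (R)-1-[2-hydroxy-4,6-bis(prop-2-en-1-yloxy)phenyl]-2-methylbutan-1-one F3; the chelated ortho-OH stays free. A double aromatic Claisen rearrangement (N,N-diethylaniline, 190 °C) moves both allyl groups to the two free ring carbons. An allyl group that reaches an occupied ortho carbon goes on by Cope shift to the free para carbon, so both pathways converge on (R)-2-methyl-1-[2,4,6-trihydroxy-3,5-di(prop-2-en-1-yl)phenyl]butan-1-one F4. Cross-metathesis of F4 with excess 2-methylbut-2-ene and second-generation Grubbs catalyst (H2IMes)(PCy3)Cl2Ru=CHPh in CH2Cl2 at 40 °C converts both allyl groups into prenyl groups and gives 6.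

Step 1. The risks are erosion of ee at the α-centre by enolisation under AlCl3/HCl, and di-acylation. Fallback setting out from 1 and 2 and coming back at 4. NaH and chloromethyl methyl ether in DMF convert 1 into 1,3,5-tris(methoxymethoxy)benzene F5. Carbonyldiimidazole followed by MeNHOMe·HCl converts 2 into (R)-N-methoxy-N,2-dimethylbutanamide F6. F5 is lithiated between two MOM ethers (n-BuLi, THF, 0 °C) and the aryllithium is acylated with F6 at −78 °C. The stable tetrahedral chelate prevents enolisation, giving (R)-2-methyl-1-[2,4,6-tris(methoxymethoxy)phenyl]butan-1-one F7. HCl in MeOH at rt removes the three MOM groups and returns 4.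

**Further compounds**
F1 | step 3 | 2-[(2R)-2-methylbutanoyl]-4,6-bis(3-methylbut-2-en-1-yl)benzene-1,3,5-triyl triacetate | CC[C@@H](C)C(=O)c1c(OC(C)=O)c(CC=C(C)C)c(OC(C)=O)c(CC=C(C)C)c1OC(C)=O
F2 | step 3 | 2-{[(2S)-3,3-dimethyloxiran-2-yl]methyl}-6-[(2R)-2-methylbutanoyl]-4-(3-methylbut-2-en-1-yl)benzene-1,3,5-triyl triacetate | CC[C@@H](C)C(=O)c1c(OC(C)=O)c(CC=C(C)C)c(OC(C)=O)c(C[C@@H]2OC2(C)C)c1OC(C)=O
F3 | step 2 | (R)-1-[2-hydroxy-4,6-bis(prop-2-en-1-yloxy)phenyl]-2-methylbutan-1-one | CC[C@@H](C)C(=O)c1c(O)cc(OCC=C)cc1OCC=C
F4 | step 2 | (R)-2-methyl-1-[2,4,6-trihydroxy-3,5-di(prop-2-en-1-yl)phenyl]butan-1-one | CC[C@@H](C)C(=O)c1c(O)c(CC=C)c(O)c(CC=C)c1O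
F5 | step 1 | 1,3,5-tris(methoxymethoxy)benzene | COCOc1cc(OCOC)cc(OCOC)c1
F6 | step 1 | (R)-N-methoxy-N,2-dimethylbutanamide | CC[C@@H](C)C(=O)N(C)OC
F7 | step 1 | (R)-2-methyl-1-[2,4,6-tris(methoxymethoxy)phenyl]butan-1-one | CC[C@@H](C)C(=O)c1c(OCOC)cc(OCOC)cc1OCOC
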